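Ring B is disconnected across C5–C6, C2–C3, C4–C5 and C1–C2. It is a resorcinol in which C2–OH, C3–CH3 and the acylated C4–O correspond to a ketene carbon and to the two carbons of a 1-acyloxypropyne. A Danheiser benzannulation can therefore build the ring directly on the ester oxygen of ring A, with the two ring B oxygens already distinguished. In one operation a diazo enone carrying the C1 ester and C6 methyl is photolysed to a vinylketene, which combines with the prop-1-ynyl ester of the tribenzyl-protected ring A acid to give the complete protected depside. Debenzylation and one ortho-formylation of ring A follow.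

Key step: step 8

Remark on the chemistry: the four starting materials are taken as purchasable, and the target has no stereocentre, so the only stereochemical element carried is the (E)-alkene of the diazo ketone, which ends inside ring B. Ring A is numbered as in the acid (C1' carbonyl-bearing, C2' O, C3' H/CHO, C4' O, C5' O, C6' CH3).

Step 1
Reactants: 1 methyl orsellinate (methyl 2,4-dihydroxy-6-methylbenzoate)
Product: 3 methyl 2,4,5-trihydroxy-6-methylbenzoate, via aryl potassium sulfate 2 (not isolated)
Conditions: K2S2O8, aq. NaOH, 5 → 20 °C, N2; then HCl to pH 1, 70 °C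
Reagents that add atoms: potassium peroxodisulfate, [K+].[K+].[O-]S(=O)(=O)OOS(=O)(=O)[O-]
Why: Elbs persulfate oxidation, in which the phenoxide attacks the peroxide through C5 (para to the C2 oxygen and ortho to the C4 oxygen); the aryl sulfate shields the new oxygen from over-oxidation in base and is hydrolysed by warm dilute acid, while the methyl ester prevents decarboxylation.

Step 2
Reactants: 3 methyl 2,4,5-trihydroxy-6-methylbenzoate
Product: 4 methyl 2,4,5-tris(benzyloxy)-6-methylbenzoate
Conditions: BnBr, K2CO3, DMF (degassed), 60 °C, N2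
Reagents that add atoms: benzyl bromide, BrCc1ccccc1
Why: Williamson etherification with excess halide should alkylate all three phenols, the chelated C2 hydroxyl included at 60 °C, and the inert atmosphere guards the electron-rich triol against air.

Step 3
Reactants: 4 methyl 2,4,5-tris(benzyloxy)-6-methylbenzoate
Product: 5 2,4,5-tris(benzyloxy)-6-methylbenzoic acid
Conditions: KOH, DMSO–H2O, 90 °C; then aq. HCl
Reagents that add atoms: potassium hydroxide, [K+].[OH-]
Why: Saponification of a di-ortho-substituted benzoate needs poorly solvated hydroxide in aqueous DMSO, conditions to which the benzyl ethers are inert.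

Step 4
Reactants: 6 1-(trimethylsilyl)propyne
Product: 7 phenyl(prop-1-yn-1-yl)iodonium trifluoromethanesulfonate
Conditions: PhI(OAc)2, Tf2O, CH2Cl2, 0 °C; then 6, 0 → 20 °C
Reagents that add atoms: (diacetoxyiodo)benzene, CC(=O)OI(OC(C)=O)c1ccccc1; trifluoromethanesulfonic anhydride, O=S(=O)(OS(=O)(=O)C(F)(F)F)C(F)(F)F
Why: Silicon-to-iodine exchange (electrophilic ipso-substitution of an alkynylsilane by the trivalent iodine triflate formed from PhI(OAc)2 and Tf2O) is the standard entry to alkynyl(phenyl)iodonium triflates.

Step 5
Reactants: 5 2,4,5-tris(benzyloxy)-6-methylbenzoic acid; 7 phenyl(prop-1-yn-1-yl)iodonium trifluoromethanesulfonate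
Product: 9 prop-1-yn-1-yl 2,4,5-tris(benzyloxy)-6-methylbenzoate, via caesium carboxylate 8 (not isolated)
Conditions: Cs2CO3, MeOH, 20 °C, then evaporation to dryness; 7, CH2Cl2–MeCN, −30 → 20 °C; non-aqueous work-up
Reagents that add atoms: none
Why: Alkynylation of a carboxylate by an alkynyl(phenyl)iodonium salt: conjugate addition to the methyl-bearing alkyne carbon, loss of PhI and a 1,2-shift in the alkylidene carbene give the alkynyl carboxylate, and because the carboxylate oxygen is the reacting centre the two ortho substituents of ring A do not hinder it.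

Step 6
Reactants: 10 butane-2,3-dione; 11 methyl (triphenylphosphoranylidene)acetate
Product: 12 methyl (E)-3-methyl-4-oxopent-2-enoate
Conditions: CH2Cl2, 0 → 20 °C, excess 10
Reagents that add atoms: none
Why: Wittig olefination with a stabilised ylide should convert one carbonyl of the diketone (kept in excess to prevent double olefination) into the (E)-enoate, with the ester trans to the acetyl group.

Step 7
Reactants: 12 methyl (E)-3-methyl-4-oxopent-2-enoate
Product: 14 methyl (E)-5-diazo-3-methyl-4-oxopent-2-enoate, via trifluoroacetyl diketone 13 (not isolated)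
Conditions: LiN(SiMe3)2, THF, −78 °C; CF3CO2CH2CF3; then MsN3, Et3N, H2O, MeCN, 20 °C
Reagents that add atoms: methanesulfonyl azide, CS(=O)(=O)N=[N+]=[N-]
Why: Detrifluoroacetylative diazo transfer: the kinetic enolate of the methyl ketone is trifluoroacetylated (Claisen condensation), and the activated diketone takes the diazo group from the sulfonyl azide while passing the trifluoroacetyl group to the sulfonamide, which avoids exposing the electron-poor alkene to diazomethane.

Step 8
Reactants: 9 prop-1-yn-1-yl 2,4,5-tris(benzyloxy)-6-methylbenzoate; 14 methyl (E)-5-diazo-3-methyl-4-oxopent-2-enoate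
Product: 19 methyl 2-hydroxy-3,6-dimethyl-4-{[2,4,5-tris(benzyloxy)-6-methylbenzoyl]oxy}benzoate, via vinylketene 15 (not isolated), via acyloxycyclobutenone 16 (not isolated), via dienylketene 17 (not isolated), via cyclohexadienone 18 (not isolated)
Conditions: hν (365 nm), slow addition of 14 (excess), ClCH2CH2Cl, 20 °C; then 80 °C
Reagents that add atoms: none
Why: Proposed new method: light expels N2 from 14 and a 1,2-shift of the alkenyl group (Wolff rearrangement, new C5–C6 bond) gives vinylketene 15, whose carbonyl carbon is attacked by the methyl-bearing carbon of ynol ester 9 in a (2+2) cycloaddition to give 3-acyloxy-4-vinylcyclobutenone 16 (C2–C3 and C4–C5); reversible 4π opening gives dienylketene 17, ring B closes by thermal 6π electrocyclisation (C1–C2) to dienone 18, and enolisation gives the salicylate. The closest known reaction is the photochemical Wolff form of the Danheiser benzannulation with alkoxy-, siloxy- and amino-alkynes; an alkynyl carboxylate has not served as the ketene partner, but its oxygen lone pair polarises the triple bond in the same sense, only more weakly. No stereocentre is created. The step needs a single regiochemistry, with the acyloxy carbon joined to the former diazo carbon and the methyl carbon to the ketene carbon, and this is secured by that polarisation together with the higher electrophilicity of the ester-substituted vinylketene. The (E)-enoate geometry keeps CO2CH3 on the outside of the closing triene and out of reach of the ketene carbon, so neither pyranone formation nor a hindered inward rotation should compete. Irradiation at 365 nm is chosen because the aryl ester and benzyl ethers do not absorb there, which avoids photo-Fries cleavage, and the chelated, flanked C2 phenol of the product is a poor trap for excess ketene.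

Step 9
Reactants: 19 methyl 2-hydroxy-3,6-dimethyl-4-{[2,4,5-tris(benzyloxy)-6-methylbenzoyl]oxy}benzoate
Product: 20 methyl 2-hydroxy-3,6-dimethyl-4-[(2,4,5-trihydroxy-6-methylbenzoyl)oxy]benzoate
Conditions: H2 (1 atm), Pd/C (palladium on carbon), EtOAc, 20 °C; filtration under argon
Reagents that add atoms: none
Why: Catalytic hydrogenolysis should cleave the three benzyl aryl ethers and leave both esters untouched; the air-sensitive triol is carried on without storage.

Step 10
Reactants: 20 methyl 2-hydroxy-3,6-dimethyl-4-[(2,4,5-trihydroxy-6-methylbenzoyl)oxy]benzoate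
Product: 21 methyl 4-[(3-formyl-2,4,5-trihydroxy-6-methylbenzoyl)oxy]-2-hydroxy-3,6-dimethylbenzoate (target)
Conditions: MgCl2, Et3N, (CH2O)n, THF (degassed), 65 °C, argon; then aq. HCl
Reagents that add atoms: paraformaldehyde (as formaldehyde), C=O
Why: Magnesium-mediated ortho-formylation (Casnati–Skattebøl) delivers formaldehyde within the magnesium phenoxide only to a carbon ortho to a phenoxide oxygen, and C3' of ring A is the only such CH in the molecule (the lone CH of ring B is para to its hydroxyl); a second formaldehyde oxidises the benzylic alkoxide to the aldehyde.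

Compound list
1 | methyl orsellinate (methyl 2,4-dihydroxy-6-methylbenzoate) | COC(=O)c1c(C)cc(O)cc1O | starting material
2 | potassium 2,4-dihydroxy-3-(methoxycarbonyl)-6-... aryl sulfate: methyl 2,4-dihydroxy-6-methyl-5-(sulfonatooxy)benzoate, potassium salt | COC(=O)c1c(C)c(OS(=O)(=O)[O-])c(O)cc1O.[K+] | intermediate
3 | methyl 2,4,5-trihydroxy-6-methylbenzoate | COC(=O)c1c(C)c(O)c(O)cc1O | intermediate
4 | methyl 2,4,5-tris(benzyloxy)-6-methylbenzoate | COC(=O)c1c(C)c(OCc2ccccc2)c(OCc2ccccc2)cc1OCc1ccccc1 | intermediate
5 | 2,4,5-tris(benzyloxy)-6-methylbenzoic acid | OC(=O)c1c(C)c(OCc2ccccc2)c(OCc2ccccc2)cc1OCc1ccccc1 | intermediate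
6 | 1-(trimethylsilyl)propyne | CC#C[Si](C)(C)C | starting material
7 | phenyl(prop-1-yn-1-yl)iodonium trifluoromethanesulfonate | CC#C[I+]c1ccccc1.[O-]S(=O)(=O)C(F)(F)F | intermediate
8 | caesium 2,4,5-tris(benzyloxy)-6-methylbenzoate | [Cs+].[O-]C(=O)c1c(C)c(OCc2ccccc2)c(OCc2ccccc2)cc1OCc1ccccc1 | intermediate
9 | prop-1-yn-1-yl 2,4,5-tris(benzyloxy)-6-methylbenzoate | CC#COC(=O)c1c(C)c(OCc2ccccc2)c(OCc2ccccc2)cc1OCc1ccccc1 | intermediate
10 | butane-2,3-dione | CC(=O)C(C)=O | starting material
11 | methyl (triphenylphosphoranylidene)acetate | COC(=O)C=P(c1ccccc1)(c1ccccc1)c1ccccc1 | starting material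
12 | methyl (E)-3-methyl-4-oxopent-2-enoate | COC(=O)/C=C(C)/C(C)=O | intermediate
13 | methyl (E)-6,6,6-trifluoro-3-methyl-4,6-dioxohex-2-enoate | COC(=O)/C=C(C)/C(=O)CC(=O)C(F)(F)F | intermediate
14 | methyl (E)-5-diazo-3-methyl-4-oxopent-2-enoate | COC(=O)/C=C(C)/C(=O)C=[N+]=[N-] | intermediate
15 | methyl (E)-3-methyl-5-oxopenta-2,4-dienoate (vinylketene) | COC(=O)/C=C(C)/C=C=O | intermediate
16 | methyl (E)-3-{3-methyl-4-oxo-2-[(2,4,5-tris(benzyloxy)-6-methylbenzoyl)oxy]cyclobut-2-en-1-yl}but-2-enoate (racemic) | COC(=O)/C=C(C)/C1C(=O)C(C)=C1OC(=O)c1c(C)c(OCc2ccccc2)c(OCc2ccccc2)cc1OCc1ccccc1 | intermediate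
17 | methyl (2E,4E)-3,6-dimethyl-7-oxo-5-[(2,4,5-tris(benzyloxy)-6-methylbenzoyl)oxy]hepta-2,4,6-trienoate (dienylketene, ketene arm cis to the enoate arm) | O=C=C(C)/C(OC(=O)c1c(C)c(OCc2ccccc2)c(OCc2ccccc2)cc1OCc1ccccc1)=C\C(C)=C\C(=O)OC | intermediate
18 | methyl 2,5-dimethyl-6-oxo-4-[(2,4,5-tris(benzyloxy)-6-methylbenzoyl)oxy]cyclohexa-2,4-diene-1-carboxylate (racemic) | COC(=O)C1C(C)=CC(OC(=O)c2c(C)c(OCc3ccccc3)c(OCc3ccccc3)cc2OCc2ccccc2)=C(C)C1=O | intermediate
19 | methyl 2-hydroxy-3,6-dimethyl-4-{[2,4,5-tris(benzyloxy)-6-methylbenzoyl]oxy}benzoate | COC(=O)c1c(C)cc(OC(=O)c2c(C)c(OCc3ccccc3)c(OCc3ccccc3)cc2OCc2ccccc2)c(C)c1O | intermediate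
20 | methyl 2-hydroxy-3,6-dimethyl-4-[(2,4,5-trihydroxy-6-methylbenzoyl)oxy]benzoate | COC(=O)c1c(C)cc(OC(=O)c2c(C)c(O)c(O)cc2O)c(C)c1O | intermediate
21 | methyl 4-[(3-formyl-2,4,5-trihydroxy-6-methylbenzoyl)oxy]-2-hydroxy-3,6-dimethylbenzoate (CNP0216802.0) | COC(=O)c1c(C)cc(OC(=O)c2c(C)c(O)c(O)c(C=O)c2O)c(C)c1O | target

Total step count: 10. Longest linear sequence: 7 steps (steps 1, 2, 3, 5, 8, 9, 10).

Steps most likely to fail

1. Step 8. The alkynyl carboxylate may capture the vinylketene too slowly, so that ketene self-reaction, acyl transfer from the vinylogous-anhydride cyclobutenone, or E-to-Z photoisomerisation followed by oxa-6π closure consumes the material. The fallback uses known depside chemistry, sets out from 5 and comes back at 19. Acid 5 and purchased methyl 2,4-dihydroxy-3,6-dimethylbenzoate F1 are treated with (CF3CO)2O in toluene at 20 °C. The mixed 2,4,5-tris(benzyloxy)-6-methylbenzoic trifluoroacetic anhydride F2 forms in the flask and should acylate the unchelated C4 hydroxyl of F1 in preference to the chelated, flanked C2 hydroxyl, giving 19. Steps 4 to 7 then drop out.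

2. Step 5. The ynol ester may be hydrated or may transfer its acyl group during formation and isolation, or the poorly soluble caesium salt may exchange too slowly with the iodonium triflate. The fallback sets out from 5 and comes back at 9. Ligand exchange of PhI(OAc)2 with two equivalents of 5 (chlorobenzene, 50 °C, reduced pressure to strip acetic acid) should give phenyliodine bis[2,4,5-tris(benzyloxy)-6-methylbenzoate] F3. Prop-1-ynyllithium F4, made from 6 and MeLi in THF at 0 °C, is added at −78 °C. The acetylide displaces one carboxylate at trivalent iodine, and the alkynyl(phenyl)iodonium carboxylate collapses with loss of iodobenzene to 9. The displaced equivalent of 5 is recovered by extraction.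

3. Step 10. The 1,2,4-trihydroxylated ring A may be oxidised by traces of air under the basic magnesium–amine conditions, or the depside ester may be slowly methanolysed by magnesium methoxide formed in the redox stage. The fallback sets out from 19 and comes back at 21.
   - Chelation-assisted cleavage (MgBr2·OEt2, toluene–Et2O, 80 °C) should remove only the benzyl ether ortho to the aroyl carbonyl, giving methyl 4-{[3,4-bis(benzyloxy)-6-hydroxy-2-methylbenzoyl]oxy}-2-hydroxy-3,6-dimethylbenzoate F5.
   - The same MgCl2, Et3N, (CH2O)n formylation, now on an air-stable monophenol of ring A, should give methyl 4-{[3,4-bis(benzyloxy)-5-formyl-6-hydroxy-2-methylbenzoyl]oxy}-2-hydroxy-3,6-dimethylbenzoate F6.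
   - Brief hydrogenolysis (H2, Pd/C (palladium on carbon), EtOAc, 20 °C) frees the last two phenols under neutral, reducing conditions and gives 21; the doubly chelated aldehyde should survive.

Further compounds
F1 | step 8 | methyl 2,4-dihydroxy-3,6-dimethylbenzoate (purchased coupling partner) | COC(=O)c1c(C)cc(O)c(C)c1O
F2 | step 8 | 2,4,5-tris(benzyloxy)-6-methylbenzoic trifluoroacetic anhydride | O=C(OC(=O)C(F)(F)F)c1c(C)c(OCc2ccccc2)c(OCc2ccccc2)cc1OCc1ccccc1
F3 | step 5 | phenyliodine bis[2,4,5-tris(benzyloxy)-6-methylbenzoate] | O=C(OI(OC(=O)c1c(C)c(OCc2ccccc2)c(OCc2ccccc2)cc1OCc1ccccc1)c1ccccc1)c1c(C)c(OCc2ccccc2)c(OCc2ccccc2)cc1OCc1ccccc1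
F4 | step 5 | prop-1-ynyllithium | [Li]C#CC
F5 | step 10 | methyl 4-{[3,4-bis(benzyloxy)-6-hydroxy-2-methylbenzoyl]oxy}-2-hydroxy-3,6-dimethylbenzoate | COC(=O)c1c(C)cc(OC(=O)c2c(C)c(OCc3ccccc3)c(OCc3ccccc3)cc2O)c(C)c1O
F6 | step 10 | methyl 4-{[3,4-bis(benzyloxy)-5-formyl-6-hydroxy-2-methylbenzoyl]oxy}-2-hydroxy-3,6-dimethylbenzoate | COC(=O)c1c(C)cc(OC(=O)c2c(C)c(OCc3ccccc3)c(OCc3ccccc3)c(C=O)c2O)c(C)c1O
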